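**Retrosynthetic overview**

1. The target is the diester of 4,4'-dihydroxy-α-truxillic acid with two identical amino alcohol units (cyclopenta[c]pyridine numbering: piperidine N2–C1–C7a–C4a–C4–C3, cyclopentane C4a–C5–C6–C7–C7a). Both ester C6–O bonds are cut first (twofold Mitsunobu esterification of the 6-epimeric alcohol with inversion), and the cyclobutane goes back to the solid-state head-to-tail [2+2] photodimer of two molecules of p-coumaric acid.
2. Enabling feature: the carbinol carbon C6 stands 1,3 to the ring-fusion carbon C4a (C6–C5–C4a). At the ketone level a C5=C4a double bond makes C4a the β-carbon of a cyclopentenone, and the N2–C3–C4(CH3) segment is the retron of an enamine from a secondary N-methylamine and propanal.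
3. The piperidine is therefore closed last, on a monocyclic amino enone: condensation with propanal, intramolecular enamine Michael addition (N2–C3 and C4–C4a) and hydrogenation of the resulting cyclic enamine (C4) in one operation.
4. The amino enone comes from (S)-4-silyloxycyclopentenone. Its silyloxy group only steers a radical aminomethylation (C7a) and is then eliminated to unveil the enone; α′-methylation sets C7 and borohydride sets C6.
5. Order of ring formation: cyclobutane (step 1), cyclopentane (brought in with the starting enone), piperidine (step 7).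

Key step: step 7

Assumption: the commercial crystal form of (E)-p-coumaric acid is taken to have the head-to-tail stacking needed for topochemical dimerization to the α-truxillic acid, and the silyloxycyclopentenone is taken as a commercial enantiopure building block.

**Route**

Step 1
Reactants: 1 (E)-p-coumaric acid (2 equiv)
Product: 2 4,4'-dihydroxy-α-truxillic acid [(1α,2α,3β,4β)-2,4-bis(4-hydroxyphenyl)cyclobutane-1,3-dicarboxylic acid]
Conditions: hν (medium-pressure Hg lamp, Pyrex filter), finely ground crystals suspended in hexane, rt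
Reagents that add atoms: none
Why: Topochemical head-to-tail [2+2] photocycloaddition of two molecules of 1 stacked as centrosymmetric pairs in the crystal should give only the α-truxillic (1,3-diacid, carboxyls trans, aryls trans) isomer, all four cyclobutane stereocenters being fixed by the lattice.

Step 2
Reactants: 2 4,4'-dihydroxy-α-truxillic acid
Product: 3 4,4'-diacetoxy-α-truxillic acid [(1α,2α,3β,4β)-2,4-bis(4-acetoxyphenyl)cyclobutane-1,3-dicarboxylic acid]
Conditions: NaOH (aq), Ac2O, 0 °C; then HCl (aq) to pH 2
Reagents that add atoms: acetic anhydride, CC(=O)OC(C)=O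
Why: Schotten–Baumann acetylation of the two phenoxides masks the phenols against O-alkylation in the later Mitsunobu step, while the carboxylates return as free acids on acidification; no stereocenter is involved.

Step 3
Reactants: 4 (4S)-4-(tert-butyldimethylsilyloxy)cyclopent-2-en-1-one; 5 N-Boc-sarcosine [N-(tert-butoxycarbonyl)-N-methylglycine]
Product: 6 tert-butyl {[(1R,2S)-2-(tert-butyldimethylsilyloxy)-4-oxocyclopentyl]methyl}(methyl)carbamate (aminomethyl trans to silyloxy)
Conditions: Ir[dF(CF3)ppy]2(dtbbpy)PF6 (1 mol %), K2HPO4, DMF, blue LEDs, rt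
Reagents that add atoms: none
Why: Photoredox decarboxylative radical conjugate addition (Giese reaction): the N-Boc-N-methylaminomethyl radical formed by oxidation of the carboxylate and loss of CO2 should add to the enone β-carbon anti to the bulky silyloxy group, which sets the future C7a.

Step 4
Reactants: 6 tert-butyl {[(1R,2S)-2-(tert-butyldimethylsilyloxy)-4-oxocyclopentyl]methyl}(methyl)carbamate
Product: 7 tert-butyl methyl{[(1S)-4-oxocyclopent-2-en-1-yl]methyl}carbamate
Conditions: DBU, CH2Cl2, 0 °C → rt
Reagents that add atoms: none
Why: E1cB elimination of the β-silyloxy group through the ketone enolate removes the spent control element and transposes the enone so that the future C4a becomes its β-carbon; the γ-stereocenter (future C7a) should survive these mild conditions.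

Step 5
Reactants: 7 tert-butyl methyl{[(1S)-4-oxocyclopent-2-en-1-yl]methyl}carbamate
Product: 9 tert-butyl methyl{[(1R,5S)-5-methyl-4-oxocyclopent-2-en-1-yl]methyl}carbamate, via lithium dienolate 8 (not isolated)
Conditions: LiN(i-Pr)2 (LDA), THF, −78 °C; then MeI, DMPU, −78 → −40 °C
Reagents that add atoms: iodomethane, CI
Why: Kinetic α′-deprotonation of the cyclopentenone gives the cross-conjugated enolate, which should be methylated anti to the neighbouring aminomethyl arm, so that C7 is set trans to C7a (also the thermodynamically preferred arrangement).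

Step 6
Reactants: 9 tert-butyl methyl{[(1R,5S)-5-methyl-4-oxocyclopent-2-en-1-yl]methyl}carbamate
Product: 10 (4R,5S)-5-methyl-4-[(methylamino)methyl]cyclopent-2-en-1-one trifluoroacetate salt
Conditions: TFA, CH2Cl2, 0 °C → rt; evaporation
Reagents that add atoms: trifluoroacetic acid, OC(=O)C(F)(F)F
Why: Acidolytic Boc cleavage (loss of the tert-butyl cation, then decarboxylation) frees the secondary amine, which is kept as its salt so that it cannot add to the enone before the key step.

Step 7
Reactants: 10 (4R,5S)-5-methyl-4-[(methylamino)methyl]cyclopent-2-en-1-one trifluoroacetate salt; 11 propanal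
Product: 14 (4R,4aS,7S,7aR)-2,4,7-trimethyloctahydro-6H-cyclopenta[c]pyridin-6-one, via propenyl enamine 12 (not isolated), via bicyclic enamine ketone 13 (not isolated)
Conditions: K2CO3, 4 Å MS, THF, 0 → 40 °C; then 10% Pd/C, H2 (1 atm), rt, same flask
Reagents that add atoms: none
Why: K2CO3 frees the secondary amine of 10, which condenses with propanal 11 to the (E)-enamine 12; its nucleophilic β-carbon (future C4) adds to the β-carbon of the cyclopentenone (future C4a), and proton transfer within the resulting iminium enolate gives the endocyclic enamine 13, which is hydrogenated in the same flask. The closest known reaction type is the intramolecular Stork enamine Michael addition of an amine-tethered acceptor (enamine annulation), followed by catalytic enamine hydrogenation. The piperidine closes in a 6-(enolendo)-exo-trig mode, N2–C3 arising from the condensation and C4–C4a from the Michael addition. C4a is controlled by the three-atom tether from C7a, which can deliver the enamine only to the enone face that carries the aminomethyl arm, so the ring fusion must be cis; C4 is controlled by syn addition of hydrogen to C3=C4 from the convex face of the cis-fused bicycle (the face of H4a and H7a, opposite C5 and C7), which places H4 cis to H4a as the target requires. The step needs C–C bond formation through the enamine in preference to N-addition to the enone, which is secured because an intramolecular aza-Michael addition would have to form an azetidine and the intermolecular one is reversible; it also needs reduction of the enamine beside the ketone, for which Pd/C at 1 atm should suffice, while C7 and C7a are untouched (C7 already sits in its favoured trans arrangement).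

Step 8
Reactants: 14 (4R,4aS,7S,7aR)-2,4,7-trimethyloctahydro-6H-cyclopenta[c]pyridin-6-one
Product: 15 6-epi-incarvilline [(4R,4aS,6S,7S,7aR)-2,4,7-trimethyloctahydro-1H-cyclopenta[c]pyridin-6-ol]
Conditions: NaBH4, MeOH, −20 → 0 °C
Reagents that add atoms: none
Why: The small hydride should attack the cyclopentanone from the convex face of the cis-fused bicycle (the face of H4a and H7a, syn to the 7-methyl group as in 2-alkylcyclopentanones), which places the hydroxyl on the concave face trans to the 7-methyl group (6S).

Step 9
Reactants: 3 4,4'-diacetoxy-α-truxillic acid (1 equiv); 15 6-epi-incarvilline (2.4 equiv)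
Product: 16 bis[(4R,4aS,6R,7S,7aR)-2,4,7-trimethyloctahydro-1H-cyclopenta[c]pyridin-6-yl] (1α,2α,3β,4β)-2,4-bis(4-acetoxyphenyl)cyclobutane-1,3-dicarboxylate
Conditions: PPh3, DEAD, THF, 0 °C → rt
Reagents that add atoms: none
Why: Twofold Mitsunobu esterification: each alkoxyphosphonium ion is displaced by a carboxylate of 3 from the convex face with inversion, which turns 6S into the required 6R at both carbinol centres and leaves the cyclobutane stereocenters untouched.

Step 10
Reactants: 16 bis[(4R,4aS,6R,7S,7aR)-2,4,7-trimethyloctahydro-1H-cyclopenta[c]pyridin-6-yl] (1α,2α,3β,4β)-2,4-bis(4-acetoxyphenyl)cyclobutane-1,3-dicarboxylate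
Product: 17 CNP0180864.2 [bis[(4R,4aS,6R,7S,7aR)-2,4,7-trimethyloctahydro-1H-cyclopenta[c]pyridin-6-yl] (1α,2α,3β,4β)-2,4-bis(4-hydroxyphenyl)cyclobutane-1,3-dicarboxylate]
Conditions: NH3 (7 M in MeOH), 0 °C
Reagents that add atoms: none
Why: Aryl acetates undergo aminolysis far faster than the hindered secondary alkyl cyclobutanecarboxylates, so ammonia should free both phenols without touching the diester or epimerizing the cyclobutane.

**Compound list**

1 | (E)-p-coumaric acid, (2E)-3-(4-hydroxyphenyl)prop-2-enoic acid | OC(=O)/C=C/c1ccc(O)cc1 | starting material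
2 | 4,4'-dihydroxy-α-truxillic acid | OC(=O)[C@H]1[C@H](c2ccc(O)cc2)[C@H](C(=O)O)[C@H]1c1ccc(O)cc1 | intermediate
3 | 4,4'-diacetoxy-α-truxillic acid | OC(=O)[C@H]1[C@H](c2ccc(OC(C)=O)cc2)[C@H](C(=O)O)[C@H]1c1ccc(OC(C)=O)cc1 | intermediate
4 | (4S)-4-(tert-butyldimethylsilyloxy)cyclopent-2-en-1-one | O=C1C=C[C@@H](O[Si](C)(C)C(C)(C)C)C1 | starting material
5 | N-Boc-sarcosine | CN(CC(=O)O)C(=O)OC(C)(C)C | starting material
6 | tert-butyl {[(1R,2S)-2-(tert-butyldimethylsilyloxy)-4-oxocyclopentyl]methyl}(methyl)carbamate | O=C1C[C@H](CN(C)C(=O)OC(C)(C)C)[C@@H](O[Si](C)(C)C(C)(C)C)C1 | intermediate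
7 | tert-butyl methyl{[(1S)-4-oxocyclopent-2-en-1-yl]methyl}carbamate | O=C1C[C@H](CN(C)C(=O)OC(C)(C)C)C=C1 | intermediate
8 | lithium (3R)-3-{[(tert-butoxycarbonyl)(methyl)amino]methyl}cyclopenta-1,4-dien-1-olate | [Li+].[O-]C1=C[C@H](CN(C)C(=O)OC(C)(C)C)C=C1 | intermediate
9 | tert-butyl methyl{[(1R,5S)-5-methyl-4-oxocyclopent-2-en-1-yl]methyl}carbamate | C[C@H]1[C@H](CN(C)C(=O)OC(C)(C)C)C=CC1=O | intermediate
10 | (4R,5S)-5-methyl-4-[(methylamino)methyl]cyclopent-2-en-1-one trifluoroacetate salt | C[C@H]1[C@H](C[NH2+]C)C=CC1=O.[O-]C(=O)C(F)(F)F | intermediate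
11 | propanal | CCC=O | starting material
12 | (4R,5S)-5-methyl-4-({methyl[(1E)-prop-1-en-1-yl]amino}methyl)cyclopent-2-en-1-one | C[C@H]1[C@H](CN(C)/C=C/C)C=CC1=O | intermediate
13 | (4aR,7S,7aR)-2,4,7-trimethyl-1,2,4a,5,7,7a-hexahydro-6H-cyclopenta[c]pyridin-6-one | C[C@H]1[C@@H]2CN(C)C=C(C)[C@@H]2CC1=O | intermediate
14 | (4R,4aS,7S,7aR)-2,4,7-trimethyloctahydro-6H-cyclopenta[c]pyridin-6-one | C[C@H]1[C@@H]2CN(C)C[C@H](C)[C@@H]2CC1=O | intermediate
15 | 6-epi-incarvilline, (4R,4aS,6S,7S,7aR)-2,4,7-trimethyloctahydro-1H-cyclopenta[c]pyridin-6-ol | C[C@H]1[C@@H]2CN(C)C[C@H](C)[C@@H]2C[C@@H]1O | intermediate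
16 | bis[(4R,4aS,6R,7S,7aR)-2,4,7-trimethyloctahydro-1H-cyclopenta[c]pyridin-6-yl] (1α,2α,3β,4β)-2,4-bis(4-acetoxyphenyl)cyclobutane-1,3-dicarboxylate | C[C@H]1[C@@H]2CN(C)C[C@H](C)[C@@H]2C[C@H]1OC(=O)[C@H]1[C@H](c2ccc(OC(C)=O)cc2)[C@H](C(=O)O[C@@H]2C[C@@H]3[C@@H](CN(C)C[C@@H]3C)[C@@H]2C)[C@H]1c1ccc(OC(C)=O)cc1 | intermediate
17 | CNP0180864.2 | C[C@H]1[C@@H]2CN(C)C[C@H](C)[C@@H]2C[C@H]1OC(=O)[C@H]1[C@H](c2ccc(O)cc2)[C@H](C(=O)O[C@@H]2C[C@@H]3[C@@H](CN(C)C[C@@H]3C)[C@@H]2C)[C@H]1c1ccc(O)cc1 | target

**Step count and risks**

Total step count: 10. Longest linear sequence: 8 steps (steps 3 to 10, from compound 4).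

Steps most likely to fail:

1. Step 7 (key step). The enamine may fail to cyclize cleanly: the freed amino enone can oligomerize by intermolecular aza-Michael addition, propanal can self-condense, or hydrogen may be delivered to C3=C4 with poor facial selectivity. The fallback sets out from 10 and comes back at 14. N-Alkylation of 10 with 2,3-dibromopropene (K2CO3, MeCN, rt) would give the N-(2-bromoallyl) amino enone F1. A reductive Heck cyclization (Pd(OAc)2, PPh3, HCO2Na, DMF, 80 °C), in which the alkenylpalladium species adds across C4a=C5 on the face of the tether and the resulting palladium enolate is reduced by formate, would close the same C4–C4a bond and give the 4-methylidene ketone F2. Hydrogenation (H2, 10% Pd/C, EtOH) from the convex face would then set C4 and return 14.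

2. Step 5. γ-Deprotonation may compete with α′-deprotonation (loss of configuration at the future C7a, migration of the double bond), and enolate exchange may cause over-methylation. The fallback sets out from 4 and comes back at 9; it puts the methyl group on the enone before the radical addition. α-Iodination of 4 (I2, pyridine, CH2Cl2) would give the iodoenone F3, and Negishi coupling (MeZnCl, Pd(PPh3)4, THF, rt) the 2-methyl enone F4. Decarboxylative radical addition of 5 to F4 under the conditions of step 3 would give the methyl silyloxy ketone F5, the radical again entering anti to the silyloxy group. DBU would then eliminate the silanol and equilibrate the α-methyl group to the trans position, giving 9.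

3. Step 8. Hydride may be delivered with insufficient or reversed facial selectivity, which would compromise C6 after the inversion in step 9. The fallback sets out from 14 and comes back at 16; it replaces invertive esterification by acylation with retention. Reduction with a bulky hydride (LiBH(s-Bu)3, THF, −78 °C), which should be steered anti to the adjacent 7-methyl group, would give the 6R alcohol incarvilline F6. Diacid 3 would be converted into the bis(acid chloride) F7 ((COCl)2, cat. DMF, CH2Cl2), and F6 acylated with it (Et3N, DMAP, CH2Cl2, 0 °C → rt) to give 16.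

**Further compounds**

F1 | step 7 | (4R,5S)-4-{[(2-bromoprop-2-en-1-yl)(methyl)amino]methyl}-5-methylcyclopent-2-en-1-one | C[C@H]1[C@H](CN(C)CC(Br)=C)C=CC1=O
F2 | step 7 | (4aR,7S,7aR)-2,7-dimethyl-4-methylideneoctahydro-6H-cyclopenta[c]pyridin-6-one | C[C@H]1[C@@H]2CN(C)CC(=C)[C@@H]2CC1=O
F3 | step 5 | (4S)-4-(tert-butyldimethylsilyloxy)-2-iodocyclopent-2-en-1-one | O=C1C(I)=C[C@@H](O[Si](C)(C)C(C)(C)C)C1
F4 | step 5 | (4S)-4-(tert-butyldimethylsilyloxy)-2-methylcyclopent-2-en-1-one | O=C1C(C)=C[C@@H](O[Si](C)(C)C(C)(C)C)C1
F5 | step 5 | tert-butyl {[(1R,2S,5S)-2-(tert-butyldimethylsilyloxy)-5-methyl-4-oxocyclopentyl]methyl}(methyl)carbamate | C[C@H]1[C@H](CN(C)C(=O)OC(C)(C)C)[C@@H](O[Si](C)(C)C(C)(C)C)CC1=O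
F6 | step 8 | incarvilline, (4R,4aS,6R,7S,7aR)-2,4,7-trimethyloctahydro-1H-cyclopenta[c]pyridin-6-ol | C[C@H]1[C@@H]2CN(C)C[C@H](C)[C@@H]2C[C@H]1O
F7 | step 8 | (1α,2α,3β,4β)-2,4-bis(4-acetoxyphenyl)cyclobutane-1,3-dicarbonyl dichloride | O=C(Cl)[C@H]1[C@H](c2ccc(OC(C)=O)cc2)[C@H](C(=O)Cl)[C@H]1c1ccc(OC(C)=O)cc1
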